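**Retrosynthetic overview**
- The two prenyl groups are added last, by double C-alkylation of the one ring carbon of the dearomatized acylphloroglucinol that still carries hydrogen.
- The C4' tertiary alcohol comes from Markovnikov hydration of an exocyclic methylene on ring B (the spiro cyclohexane).
- Ring B and the spiro centre come from one palladium-catalysed intramolecular ipso-allylation of a 3-alkylated 2,4,6-trihydroxyacetophenone, which dearomatizes ring A.
- The arene–CH2 bond comes from Michael addition of the acylphloroglucinol to a 2-methylidenecyclopentanone; the C1' carbinol comes from methyl addition to that ketone.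
- Ring C (cyclopentane) is bought as cyclopentenone and made chiral by asymmetric conjugate addition with aldol trapping. Ring order: C and A are bought, B is formed in the key step.

Assumption: the Trost ligand in step 5 is used as the matched enantiomer for the 1R spiro centre (identified by a two-ligand test); descriptors of 13–17 refer to the tautomers drawn.

Step 1
Reactants: 1 cyclopent-2-en-1-one; 2 isopropenylmagnesium bromide; 3 formaldehyde
Product: 6 (2R,3R)-2-(hydroxymethyl)-3-(prop-1-en-2-yl)cyclopentan-1-one, via alkenylzirconocene 4 (not isolated), via zirconium enolate 5 (not isolated)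
Conditions: 2, Cp2ZrCl2, THF, 0 °C; [Rh(cod)(MeCN)2]BF4 (5 mol %), (R)-BINAP (6 mol %), 1, THF, 25 °C; then CH2O (THF solution), −78 → 0 °C; H2O
Reagents that add atoms: isopropenylmagnesium bromide 2, CC(=C)[Mg]Br; formaldehyde 3, C=O
Why: Rhodium/(R)-BINAP-catalysed asymmetric conjugate addition of the alkenylzirconium (Hayashi–Miyaura type) sets C3 as R by enantioface-selective insertion of the enone into the Rh–alkenyl bond, and the regiodefined zirconium enolate is hydroxymethylated anti to the new substituent (tandem conjugate addition–aldol), so C2 is R (trans, also the thermodynamic arrangement).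

Step 2
Reactants: 6 (2R,3R)-2-(hydroxymethyl)-3-(prop-1-en-2-yl)cyclopentan-1-one
Product: 7 (2R,3R)-3-(3-chloroprop-1-en-2-yl)-2-(hydroxymethyl)cyclopentan-1-one
Conditions: Ca(OCl)2, CO2 (dry ice), CH2Cl2/H2O, 0 °C
Reagents that add atoms: calcium hypochlorite, Ca(OCl)2, [Ca+2].[O-]Cl.[O-]Cl
Why: Ene-type allylic chlorination of the 1,1-disubstituted alkene by hypochlorous acid gives the 2-(chloromethyl)allyl group with transposition of the double bond; ketone, primary alcohol and both stereocentres are untouched.

Step 3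
Reactants: 7 (2R,3R)-3-(3-chloroprop-1-en-2-yl)-2-(hydroxymethyl)cyclopentan-1-one; 8 2,4,6-trihydroxyacetophenone
Product: 10 (2S,3R)-2-[(3-acetyl-2,4,6-trihydroxyphenyl)methyl]-3-(3-chloroprop-1-en-2-yl)cyclopentan-1-one, via exocyclic enone 9 (not isolated)
Conditions: MsCl, Et3N, CH2Cl2, −20 → 0 °C; then 8 (2 equiv), NaOAc, AcOH/MeCN, 0 → 25 °C
Reagents that add atoms: none
Why: Mesylation and E1cB elimination give the exocyclic enone, which the electron-rich ring carbon C3 of the phloroglucinol attacks in a Michael addition (C-alkylation); the α-centre re-forms by protonation under thermodynamic control, anti to the C3 substituent (2S,3R, trans), and the buffered medium keeps the phenoxide from attacking the allylic chloride prematurely.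

Step 4
Reactants: 10 (2S,3R)-2-[(3-acetyl-2,4,6-trihydroxyphenyl)methyl]-3-(3-chloroprop-1-en-2-yl)cyclopentan-1-one; 11 methylmagnesium bromide
Product: 12 1-[3-({(1S,2R,5R)-5-(3-chloroprop-1-en-2-yl)-2-hydroxy-2-methylcyclopentyl}methyl)-2,4,6-trihydroxyphenyl]ethan-1-one
Conditions: MeMgBr (6 equiv), CeCl3 (3 equiv), THF, −78 → −20 °C; then H2O
Reagents that add atoms: methylmagnesium bromide 11, C[Mg]Br
Why: Organocerium 1,2-addition (Imamoto conditions) occurs only at the cyclopentanone, the acetyl group being deactivated as a tris-phenoxide, and from the face anti to the adjacent benzylic substituent, as in additions to 2,3-trans-disubstituted cyclopentanones of the prostanoid series, which places OH cis to the CH2Ar arm (new centre R).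

Step 5
Reactants: 12 1-[3-({(1S,2R,5R)-5-(3-chloroprop-1-en-2-yl)-2-hydroxy-2-methylcyclopentyl}methyl)-2,4,6-trihydroxyphenyl]ethan-1-one
Product: 13 (1R,1'R,3a'R,7a'S)-3-acetyl-1',4,6-trihydroxy-1'-methyl-4'-methylidene-1',2',3',3a',4',5',7',7a'-octahydrospiro[cyclohexane-1,6'-indene]-3,5-dien-2-one
Conditions: Pd2(dba)3·CHCl3 (2.5 mol %), DACH-phenyl Trost ligand (7.5 mol %, whichever enantiomer delivers the 1R spiro centre), Cs2CO3 (1.1 equiv), 1,4-dioxane (0.01 M), 25 °C
Reagents that add atoms: none
Why: Proposed new method: oxidative addition of zerovalent palladium to the allylic chloride gives a 2-substituted π-allyl with two equivalent CH2 termini, which the cesium phenoxide attacks through its already substituted carbon C3 in a 6-exo ipso ring closure that breaks aromaticity and forms ring B and the spiro centre at once; the chiral pocket of the Trost ligand must place the C4 flank (not C2) axial, syn to H-7a', to give the 1R centre, the closest known reactions being palladium-catalysed intramolecular ipso-allylic dearomatization of phenols to spirocyclohexadienones and Trost-ligand-controlled allylic dearomatization of naphthols and acylphloroglucinols.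

Step 6
Reactants: 13 (1R,1'R,3a'R,7a'S)-3-acetyl-1',4,6-trihydroxy-1'-methyl-4'-methylidene-1',2',3',3a',4',5',7',7a'-octahydrospiro[cyclohexane-1,6'-indene]-3,5-dien-2-one
Product: 14 (1R,1'R,3a'R,4'R,7a'S)-3-acetyl-1',4,4',6-tetrahydroxy-1',4'-dimethyl-1',2',3',3a',4',5',7',7a'-octahydrospiro[cyclohexane-1,6'-indene]-3,5-dien-2-one
Conditions: Co(acac)2 (20 mol %), PhSiH3 (2 equiv), O2 (1 atm), THF/i-PrOH, 0 → 25 °C
Reagents that add atoms: dioxygen, O=O
Why: Mukaiyama hydration: hydrogen-atom transfer to the CH2 terminus gives the tertiary C4' radical, which O2 traps from the equatorial direction because the axial face is blocked by the axial C6 flank of ring A and by H-7a' (1,3-diaxial), so OH is equatorial and methyl axial (4'R).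

Step 7
Reactants: 14 (1R,1'R,3a'R,4'R,7a'S)-3-acetyl-1',4,4',6-tetrahydroxy-1',4'-dimethyl-1',2',3',3a',4',5',7',7a'-octahydrospiro[cyclohexane-1,6'-indene]-3,5-dien-2-one; 15 prenyl bromide
Product: 17 (1R,1'R,3a'R,4'R,7a'S)-3-acetyl-1',4,4'-trihydroxy-1',4'-dimethyl-5,5-bis(3-methylbut-2-en-1-yl)-1',2',3',3a',4',5',7',7a'-octahydrospiro[cyclohex-3-ene-1,6'-indene]-2,6-dione, via monoprenyl dienone 16 (not isolated)
Conditions: prenyl bromide (2.4 equiv), NaOMe (4 equiv), MeOH, 0 → 25 °C
Reagents that add atoms: prenyl bromide 15, CC(C)=CCBr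
Why: Double C-alkylation (gem-diprenylation, as in lupulone-type syntheses) of the vinylogous-acid enolate at C5, the only ring carbon still bearing hydrogen; no stereocentre is formed, and the quaternary spiro centre and tertiary alcohols cannot epimerize.

**Compound list**
1 | cyclopent-2-en-1-one | O=C1CCC=C1 | starting material
2 | isopropenylmagnesium bromide | CC(=C)[Mg]Br | starting material
3 | formaldehyde | C=O | starting material
4 | chloro(prop-1-en-2-yl)bis(cyclopentadienyl)zirconium, Cp2Zr(Cl)C(CH3)=CH2 | C=C(C)[Zr](Cl)(C1C=CC=C1)C1C=CC=C1 | intermediate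
5 | chlorobis(cyclopentadienyl)zirconium (3R)-3-(prop-1-en-2-yl)cyclopent-1-en-1-olate | C=C(C)[C@@H]1CCC(O[Zr](Cl)(C2C=CC=C2)C2C=CC=C2)=C1 | intermediate
6 | (2R,3R)-2-(hydroxymethyl)-3-(prop-1-en-2-yl)cyclopentan-1-one | O=C1CC[C@@H](C(C)=C)[C@@H]1CO | intermediate
7 | (2R,3R)-3-(3-chloroprop-1-en-2-yl)-2-(hydroxymethyl)cyclopentan-1-one | O=C1CC[C@@H](C(CCl)=C)[C@@H]1CO | intermediate
8 | 2,4,6-trihydroxyacetophenone | CC(=O)c1c(O)cc(O)cc1O | starting material
9 | (3R)-3-(3-chloroprop-1-en-2-yl)-2-methylidenecyclopentan-1-one | O=C1CC[C@@H](C(CCl)=C)C1=C | intermediate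
10 | (2S,3R)-2-[(3-acetyl-2,4,6-trihydroxyphenyl)methyl]-3-(3-chloroprop-1-en-2-yl)cyclopentan-1-one | O=C1CC[C@@H](C(CCl)=C)[C@@H]1Cc1c(O)cc(O)c(C(C)=O)c1O | intermediate
11 | methylmagnesium bromide | C[Mg]Br | starting material
12 | 1-[3-({(1S,2R,5R)-5-(3-chloroprop-1-en-2-yl)-2-hydroxy-2-methylcyclopentyl}methyl)-2,4,6-trihydroxyphenyl]ethan-1-one | CC(=O)c1c(O)cc(O)c(C[C@H]2[C@@H](CC[C@@]2(C)O)C(CCl)=C)c1O | intermediate
13 | (1R,1'R,3a'R,7a'S)-3-acetyl-1',4,6-trihydroxy-1'-methyl-4'-methylidene-1',2',3',3a',4',5',7',7a'-octahydrospiro[cyclohexane-1,6'-indene]-3,5-dien-2-one (trans-fused hydrindane) | CC(=O)C1=C(O)C=C(O)[C@]2(C[C@H]3[C@@H](CC[C@@]3(C)O)C(=C)C2)C1=O | intermediate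
14 | (1R,1'R,3a'R,4'R,7a'S)-3-acetyl-1',4,4',6-tetrahydroxy-1',4'-dimethyl-1',2',3',3a',4',5',7',7a'-octahydrospiro[cyclohexane-1,6'-indene]-3,5-dien-2-one | CC(=O)C1=C(O)C=C(O)[C@]2(C[C@H]3[C@@H](CC[C@@]3(C)O)[C@](C)(O)C2)C1=O | intermediate
15 | prenyl bromide (1-bromo-3-methylbut-2-ene) | CC(C)=CCBr | starting material
16 | (1R,1'R,3a'R,4'R,7a'S)-3-acetyl-1',4,4',6-tetrahydroxy-1',4'-dimethyl-5-(3-methylbut-2-en-1-yl)-1',2',3',3a',4',5',7',7a'-octahydrospiro[cyclohexane-1,6'-indene]-3,5-dien-2-one | CC(=O)C1=C(O)C(CC=C(C)C)=C(O)[C@]2(C[C@H]3[C@@H](CC[C@@]3(C)O)[C@](C)(O)C2)C1=O | intermediate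
17 | (1R,1'R,3a'R,4'R,7a'S)-3-acetyl-1',4,4'-trihydroxy-1',4'-dimethyl-5,5-bis(3-methylbut-2-en-1-yl)-1',2',3',3a',4',5',7',7a'-octahydrospiro[cyclohex-3-ene-1,6'-indene]-2,6-dione | CC(=O)C1=C(O)C(CC=C(C)C)(CC=C(C)C)C(=O)[C@]2(C[C@H]3[C@@H](CC[C@@]3(C)O)[C@](C)(O)C2)C1=O | target

**Total step count:** 7. **Longest linear sequence:** 7 steps (from 1; the aromatic feedstock 8 enters at step 3).

**Steps most likely to fail, with fallbacks**

First, the dearomative spirocyclisation (step 5). The two flanks of C3 differ only remotely, so the sense and level of selectivity at the spiro centre rest on unproven ligand control. The fallback is a stereospecific ring-contracting dearomative Claisen rearrangement that sets out from 7 and 8 and comes back at 13. K2CO3 in acetone alkylates the most acidic para-OH of 8 with 7 to give the para-O-allyl ether F1. MsCl/Et3N then gives the exocyclic enone F2, which at high dilution (NaOAc/AcOH or DBU, MeCN) closes by intramolecular Michael addition of C3 to the eight-membered aryl ether ketone F3. MeMgBr/CeCl3 gives the tertiary alcohol F4. Heating F4 (toluene, 150 °C, sealed tube) causes a [3,3] shift through a twin-chair bicyclic transition state. The allyl terminus can reach only the substituted ortho carbon C3, and the carbon whose oxygen carried the allyl group (C4) must end up axial, so 13 forms with the required spiro configuration.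

Second, the hydration (step 6). The facial selectivity of O2 capture is an argument rather than a precedent, and the enolized triketone may interfere with the cobalt/silane/O2 system. The fallback sets out from 13 and comes back at 14. OsO4 (cat.)/NMO dihydroxylates the exocyclic alkene from the equatorial face, for the same steric reason, to give the diol F5. TsCl with Et3N and catalytic Bu2SnO gives the primary tosylate F6; any enol sulfonate on ring A is cleaved on basic work-up. LiEt3BH then replaces the tosylate by hydride to give 14.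

Third, the three-component opening (step 1). Transfer of an α-substituted alkenyl group from zirconium to rhodium and clean trapping by formaldehyde are the uncertain points. The fallback sets out from 1 and comes back at 9. Morita–Baylis–Hillman reaction of 1 with aqueous formaldehyde (imidazole) gives 2-(hydroxymethyl)cyclopent-2-en-1-one F7, and Ac2O/pyridine gives its acetate F8. Rhodium-catalysed conjugate addition of isopropenylboronic acid pinacol ester ([Rh(cod)OH]2, (R)-BINAP, KOH, dioxane/H2O) followed by β-acetoxy elimination gives (3S)-2-methylidene-3-(prop-1-en-2-yl)cyclopentan-1-one F9, which has the same spatial arrangement at C3 as 6. Ca(OCl)2/CO2 converts F9 into 9, which is taken into the second half of step 3.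

**Further compounds**
F1 | step 5 | 1-[2,6-dihydroxy-4-({2-[(1R,2R)-2-(hydroxymethyl)-3-oxocyclopentyl]prop-2-en-1-yl}oxy)phenyl]ethan-1-one | O=C1CC[C@@H](C(COc2cc(O)c(C(C)=O)c(O)c2)=C)[C@@H]1CO
F2 | step 5 | 1-[2,6-dihydroxy-4-({2-[(1S)-2-methylidene-3-oxocyclopentyl]prop-2-en-1-yl}oxy)phenyl]ethan-1-one | O=C1CC[C@@H](C(COc2cc(O)c(C(C)=O)c(O)c2)=C)C1=C
F3 | step 5 | eight-membered aryl ether ketone: O4 of the acetophenone joined through CH2–C(=CH2) to C3 (R) of the cyclopentanone, whose C2 (S) is joined through CH2 to ring carbon C3 of the arene | O=C1CC[C@@H](C(=C)COc2cc(O)c(C(C)=O)c(O)c2C3)[C@@H]13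
F4 | step 5 | tertiary alcohol from F3: the ring ketone replaced by C(CH3)OH, cyclopentane centres 1S,2R,5R as in 12 | CC(=O)c1c(O)cc3c(C[C@H]2[C@@H](CC[C@@]2(C)O)C(=C)CO3)c1O
F5 | step 6 | (1R,1'R,3a'R,4'R,7a'S)-3-acetyl-1',4,4',6-tetrahydroxy-4'-(hydroxymethyl)-1'-methyl-1',2',3',3a',4',5',7',7a'-octahydrospiro[cyclohexane-1,6'-indene]-3,5-dien-2-one | CC(=O)C1=C(O)C=C(O)[C@]2(C[C@H]3[C@@H](CC[C@@]3(C)O)[C@](CO)(O)C2)C1=O
F6 | step 6 | 4'-CH2 4-methylbenzenesulfonate of F5 | CC(=O)C1=C(O)C=C(O)[C@]2(C[C@H]3[C@@H](CC[C@@]3(C)O)[C@](COS(=O)(=O)c4ccc(C)cc4)(O)C2)C1=O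
F7 | step 1 | 2-(hydroxymethyl)cyclopent-2-en-1-one | O=C1CCC=C1CO
F8 | step 1 | (5-oxocyclopent-1-en-1-yl)methyl acetate | CC(=O)OCC1=CCCC1=O
F9 | step 1 | (3S)-2-methylidene-3-(prop-1-en-2-yl)cyclopentan-1-one | O=C1CC[C@@H](C(C)=C)C1=C
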